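All compound numbers refer to the compound list after the steps.

## The problem

Target 15 is a 5,7-dihydroxyflavone (ring A the oxygenated benzo ring, ring C the 4-pyranone, ring B the C2 phenyl) that carries an (R)-1-methylpiperidin-2-yl group on C6, the ring A carbon flanked by both hydroxyls. The skeleton therefore needs one aryl–C(sp3) bond, C6–C2', at the most hindered carbon of an electron-rich arene, and it must be made at C6 and not at the electronically similar C8, which aminoalkylation of a preformed flavone does not distinguish well. C2' is the only stereocentre; it is benzylic and α to a tertiary amine, nothing else in the molecule can relay chirality to it, and so its configuration has to come from a chiral reagent or catalyst. C2' is also the fragile point: with oxygen ortho, ortho and para to it, the C2'–N1' bond can ionise in hot acid or, once the phenols are free, through a quinone methide, so the stereocentre should not see prolonged heating in acid and the phenols are best freed last. The chromone, a vinylogous ester with a C2=C3 double bond, does not tolerate hydrides, organometallics or hydrogenation, so all reductive and organometallic chemistry must precede ring C, and the basic nitrogen must be kept from binding metal catalysts. The enabling feature is that N1' and C2'–C6' form a saturated six-membered azacycle, the hexahydro form of a 1-methylpyridinium bonded through its C2 to ring A. C2' can therefore be created by adding hydrogen to a flat, achiral 2-arylpyridinium, and the C6–C2' bond can be made earlier as a biaryl bond. Because C6 lies between two oxygens and para to the third (the future O1), the arene at that stage (2) has a mirror plane through that carbon, and the C6/C8 question does not arise.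

## Retrosynthesis

**15 ⇒ 14 (two O–CH3 bonds).** The C5 and C7 hydroxyls are carried as methyl ethers to the end. They direct the metalation, survive organolithium, hydrogenation and strong acid, and keep the quinone methide pathway closed until the last operation. Cutting here rather than earlier leaves one deprotection on a finished skeleton. The forward step must cleave the chelated C5 ether and the less reactive C7 ether without ionising C2'–N1'.

**14 ⇒ 13 ⇒ 12 ⇒ 10 + 11 (C4–C4a, then O1–C2).** Ring C is opened first at the acyl–arene bond C4–C4a, which gives the aryloxycinnamic acid 13 and its ester 12, and then at the aryl ether bond O1–C2, which gives phenol 10 and alkynoate 11. The classical diketone-rearrangement route would first require C-acylation of ring A, whereas this cut needs only the phenol oxygen para to the piperidine. The two positions ortho to that oxygen in 10 are equivalent, so only one flavone can form. Compound 10 has no ring C and 11 is commercial. The forward sequence asks for a conjugate addition of a hindered-ring phenoxide, a mild saponification, and a ring closure in acid short enough to spare C2'.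

**10 ⇒ 9 (O–Si).** The oxygen that becomes O1 must be distinguishable from the two that become the C5 and C7 hydroxyls. A bulky silyl ether does this, and unlike a benzyl ether it tolerates the aryllithium stage. The forward step is a fluoride deprotection.

**9 ⇒ 7 (no skeletal bond; six C–H bonds at C2'–C6').** The N-methylpiperidine is taken back to the 1-methylpyridinium salt 7. The neighbouring options build the piperidine on ring A by C–C or C–N bond formation and then have to add the N-methyl group. This cut buys the ring intact, carries the methyl group as the activating group, and gives an achiral precursor with no stereocentre. The forward reaction must reduce a cationic heteroarene enantioselectively at a carbon bearing a doubly ortho-substituted aryl group, and must leave the benzene ring and the silyl ether alone.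

**7 ⇒ 6 (N–CH3).** Quaternisation is placed directly before the hydrogenation so that the neutral pyridine 6, which is easier to purify, is the product of the cross-coupling. The forward step is alkylation of a hindered but exposed pyridine nitrogen.

**6 ⇒ 2 + 3, through 4 and 5 (aryl–pyridyl C–C bond).** The biaryl bond is cut to an arylmetal and 2-bromopyridine 3. The carbon between the two methoxy groups of 2 carries the most acidic C–H of the arene, so directed metalation to 4 and transmetalation to 5 place the metal exactly where the bond is needed. The alternative, halogenating ring A, would have to choose between similar positions. The forward step is a cross-coupling of a doubly ortho-substituted arylzinc.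

**2 ⇒ 1 (O–Si).** Silylation of commercial 3,5-dimethoxyphenol 1, which removes the acidic proton and marks the future O1.

## Roads not taken

Alternative 1: Ring C is cut at C3–C4 and O1–C2, back to the salicylaldehyde tert-butyl (R)-2-(3-formyl-4-hydroxy-2,6-dimethoxyphenyl)piperidine-1-carboxylate A1 and the benzoyl sulfoxonium ylide A2.
- Forward step: under [Cp*RhCl2]2 (a trivalent rhodium precatalyst) with AgSbF6 and NaOAc, the phenol directs metalation of the formyl C–H bond. The ylide delivers a carbene that inserts into the acyl–rhodium bond (C3–C4), and cyclodehydration closes O1–C2 to give the N-Boc flavone A3.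
- Merits: a convergent, nearly neutral annulation that avoids strong acid altogether.
- Weak points: it says nothing about how C2' is set, so A1 must come from a separate asymmetric synthesis. The nitrogen has to be carried as a carbamate to keep it off rhodium and silver, which costs a deprotection and an N-methylation after A3, before the ether cleavage. The formyl group of A1 sits between a hydroxyl and a methoxy group, where decarbonylation of the acyl–rhodium species and competing coordination are plausible.
- Comparison: for ring C alone this road is gentler than the chosen acid closure and one operation shorter (formylation and annulation against addition, saponification and cyclisation). Against that, the chosen plan uses no precious metal for ring C, needs no nitrogen protecting group, and solves the stereocentre, which this alternative leaves open.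

Alternative 2: The C2'–C3' bond is cut, back to the (S)-tert-butanesulfinyl aldimine A4 and 4-chlorobutylmagnesium bromide A5.
- Forward step: A5 adds to A4 through the usual closed, magnesium-chelated transition state to give the sulfinamide A6 with (R) configuration at the new carbon. The piperidine is then closed by N-alkylation.
- Merits: auxiliary control of this kind is predictable, the diastereomers of A6 are separable so the stereochemical purity can be upgraded, and no pressure equipment or ligand screening is needed. In reliability of stereocontrol this road is stronger than the chosen one.
- Weak points: the imine carbon of A4 is flanked by two methoxy groups, which slow the addition and can bind magnesium in competition with the sulfinyl oxygen, so the selectivity is less certain than in ordinary cases. The auxiliary is stoichiometric. After A6, ring closure, sulfinyl removal, N-methylation and debenzylation are needed before the phenol stage, about eight operations from 1 against five to reach 10. A4 itself requires a regioselective formylation of an arene with two kinds of open position.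
- Comparison: the chosen plan offers a catalytic source of chirality, a purchased azacycle with the N-methyl group in place, and regiochemistry fixed by metalation. It pays with an asymmetric step whose selectivity on this substrate is unproven.

Alternative 3: The N1'–C2' and N1'–C6' bonds are cut, back to the chloroketone 1-[4-(benzyloxy)-2,6-dimethoxyphenyl]-5-chloropentan-1-one A7.
- Forward step: an (R)-selective transaminase with its pyridoxal cofactor and an amine donor converts A7 into the primary amine A8, which displaces chloride spontaneously to give piperidine A9.
- Merits: where an enzyme accepts the substrate, the enantiomeric purity is usually higher than any hydrogenation catalyst gives, and the conditions are aqueous and ambient. The stereocentre and the ring form in one operation without nitrogen protection. In these respects it is better than the chosen plan.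
- Weak points: A7 is a ketone with two large groups, a doubly ortho-substituted and twisted aryl ring and a four-carbon chain, where transaminases normally require one small substituent. It is poorly soluble in water, and it can be lost to background hydrolysis of the chloride. A9 still needs N-methylation and debenzylation, and A7 needs a regioselective acylation.
- Comparison: the chosen plan has a substrate activated by its own positive charge, a small-molecule catalyst whose ligand can be varied rationally, and the N-methyl group delivered without a separate step.

Key step: step 4

Assumption: the sense of induction of the P,N ligand on an N-methyl substrate cannot be predicted with confidence. The route uses whichever antipode of the ligand delivers the (R)-amine, established by a trial reduction, and calls it the (R)-inducing ligand.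

## Route

Step 1
Reactants: 1 3,5-dimethoxyphenol
Product: 2 (3,5-dimethoxyphenoxy)triisopropylsilane
Conditions: TIPSCl, imidazole, DMF, rt
Reagents that add atoms: chlorotriisopropylsilane (TIPSCl), CC(C)[Si](Cl)(C(C)C)C(C)C
Why: Imidazole-mediated O-silylation of a phenol; the bulky triisopropylsilyl group removes the acidic O–H before the organolithium step, resists 1,3-migration to an ortho carbanion, and is a hindered, weakly coordinating substituent that will not compete as a metalation director in step 2.

Step 2
Reactants: 2 (3,5-dimethoxyphenoxy)triisopropylsilane; 3 2-bromopyridine
Product: 6 2-[2,6-dimethoxy-4-(triisopropylsilyloxy)phenyl]pyridine, via aryllithium 4 (not isolated), via arylzinc chloride 5 (not isolated)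
Conditions: n-BuLi, THF, 0 °C → rt; ZnCl2, THF, 0 °C → rt; 3, Pd(PPh3)4 (5 mol %), THF, 65 °C
Reagents that add atoms: n-butyllithium, [Li]CCCC; zinc chloride, Cl[Zn]Cl
Why: Directed ortho-metalation followed by Negishi coupling: the C–H between the two methoxy groups is the most acidic and its lithium is held by both oxygens, whereas the positions beside the silyloxy group are not competitive, so 4 forms on the carbon through which the mirror plane of 2 passes; transmetalation gives 5, which couples with the activated C2–Br bond of 3 under zerovalent palladium, a pairing well known for 2,6-dialkoxyarylzinc halides. The lithium of 4 and the zinc and chlorine of 5 are lost on coupling, so 6 holds only atoms of 2 and 3.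

Step 3
Reactants: 6 2-[2,6-dimethoxy-4-(triisopropylsilyloxy)phenyl]pyridine
Product: 7 2-[2,6-dimethoxy-4-(triisopropylsilyloxy)phenyl]-1-methylpyridin-1-ium iodide
Conditions: MeI (excess), MeCN, 70 °C, sealed vessel; precipitate with Et2O
Reagents that add atoms: iodomethane, CI
Why: Menshutkin N-alkylation: the pyridine nitrogen is the only nucleophilic heteroatom, its in-plane lone pair remains reachable by the small electrophile although the aryl group is twisted beside it, and the salt should crystallise on adding ether, which removes neutral impurities before the catalytic step.

Step 4
Reactants: 7 2-[2,6-dimethoxy-4-(triisopropylsilyloxy)phenyl]-1-methylpyridin-1-ium iodide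
Product: 9 (R)-2-[2,6-dimethoxy-4-(triisopropylsilyloxy)phenyl]-1-methylpiperidine, via cyclic iminium iodide 8 (not isolated)
Conditions: H2 (50 bar), [Ir(cod)Cl]2 (2 mol %), (R)-inducing P-stereogenic dihydrobenzooxaphosphole P,N ligand of the MeO-BoQPhos type (4.4 mol %), THF, 40 °C; then aq K2CO3
Reagents that add atoms: none
Why: This is the iridium-catalysed asymmetric hydrogenation of a 2-arylpyridinium salt, a reaction type established for N-benzyl 2-aryl and 2-alkyl salts and applied here to an N-methyl, doubly ortho-substituted member of the same class. The monovalent iridium precatalyst and the ligand form trivalent iridium hydrides under H2, which transfer hydride to the cationic ring by an outer-sphere path; the dihydropyridine so formed is an enamine that is protonated by the acid released on heterolytic H2 cleavage, reduced again to the cyclic enamine, and protonated at C3' to give iminium 8. The last hydride transfer, to C2' of 8, is enantiodetermining, and because the enamine–iminium equilibrium is fast the configuration is fixed only at that point. No ring is closed and no skeletal bond is formed; three molecules of H2 are added to an existing ring. C2' is controlled solely by the chiral ligand on iridium (catalyst control on an achiral substrate), and the ligand antipode that exposes the face leading to (R) is used. The step needs enantioface selection at the C=N+ bond of 8 and chemoselectivity for the pyridinium over the benzene ring and the Si–O bond. Quaternisation makes the heterocycle the only electrophilic, weakly aromatic ring and stops nitrogen from binding iridium, while the two ortho methoxy groups hold the arene perpendicular, so it is neither conjugated with nor reduced along with the C=N+ bond and presents one large, well-defined group to the ligand pocket. The amine leaves the cycle as its hydroiodide, which cannot inhibit the catalyst, and is freed by the carbonate wash.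

Step 5
Reactants: 9 (R)-2-[2,6-dimethoxy-4-(triisopropylsilyloxy)phenyl]-1-methylpiperidine
Product: 10 (R)-3,5-dimethoxy-4-(1-methylpiperidin-2-yl)phenol
Conditions: TBAF, THF, 0 °C → rt; aq NH4Cl
Reagents that add atoms: none
Why: Fluoride-mediated cleavage of an aryl silyl ether, driven by Si–F bond formation; the methyl ethers, the tertiary amine and C2' are inert to fluoride, and the buffered quench returns the aminophenol near its isoelectric point for extraction.

Step 6
Reactants: 10 (R)-3,5-dimethoxy-4-(1-methylpiperidin-2-yl)phenol; 11 ethyl 3-phenylprop-2-ynoate (ethyl phenylpropiolate)
Product: 12 ethyl (Z)-3-{3,5-dimethoxy-4-[(R)-1-methylpiperidin-2-yl]phenoxy}-3-phenylprop-2-enoate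
Conditions: K2CO3, DMF, 80 °C
Reagents that add atoms: none
Why: Base-mediated oxa-Michael addition of a phenoxide to an aryl alkynoate, the first stage of the Ruhemann flavone synthesis; the phenoxide is the only competent nucleophile (the tertiary amine can add only reversibly), and the alkene geometry is not critical because the push–pull double bond equilibrates in the acid of step 8, so 12 is drawn as the Z isomer required for ring closure and any E isomer is carried along.

Step 7
Reactants: 12 ethyl (Z)-3-{3,5-dimethoxy-4-[(R)-1-methylpiperidin-2-yl]phenoxy}-3-phenylprop-2-enoate
Product: 13 (Z)-3-{3,5-dimethoxy-4-[(R)-1-methylpiperidin-2-yl]phenoxy}-3-phenylprop-2-enoic acid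
Conditions: LiOH, THF/MeOH/H2O, rt → 40 °C; aq HCl to pH 6–7
Reagents that add atoms: lithium hydroxide, [Li+].[OH-] (its oxygen becomes a carboxyl oxygen)
Why: Ester saponification; the β-aryloxy group of the vinylogous carbonate is retained under mild hydroxide as in the classical sequence, C2' carries no acidic hydrogen so its configuration is untouched, and neutralisation to the isoelectric point gives the amino acid, which is used crude.

Step 8
Reactants: 13 (Z)-3-{3,5-dimethoxy-4-[(R)-1-methylpiperidin-2-yl]phenoxy}-3-phenylprop-2-enoic acid
Product: 14 (R)-5,7-dimethoxy-6-(1-methylpiperidin-2-yl)-2-phenyl-4H-chromen-4-one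
Conditions: P2O5/CH3SO3H (1:10 w/w), 40 °C; ice, then aq NaOH to pH 10
Reagents that add atoms: none
Why: Intramolecular Friedel–Crafts acylation closing the six-membered ring at C4–C4a through the mixed anhydride or acylium ion formed by P2O5 in CH3SO3H, the second stage of the Ruhemann synthesis; the two positions ortho to the aryloxy oxygen are equivalent, each lying beside a methoxy group and para to the other, so only one flavone can form and it forms far faster than closure onto the phenyl group. The amine is present as its ammonium salt, which keeps nitrogen out of the chemistry, and the moderate temperature and short time are chosen to spare the C2'–N1' bond.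

Step 9
Reactants: 14 (R)-5,7-dimethoxy-6-(1-methylpiperidin-2-yl)-2-phenyl-4H-chromen-4-one
Product: 15 (R)-5,7-dihydroxy-6-(1-methylpiperidin-2-yl)-2-phenyl-4H-chromen-4-one
Conditions: BBr3 (6 equiv), CH2Cl2, −78 °C → rt; ice-water, aq NaHCO3 to pH 8
Reagents that add atoms: none
Why: Lewis acid ether cleavage with BBr3 (O–B coordination, then bromide attack at methyl); the C5 ether is assisted by chelation to the C4 carbonyl and the C7 ether follows with excess reagent, one equivalent being held by the amine. C2' is not a reacting centre, and the cold start and near-neutral work-up are chosen to keep the C2'–N1' bond intact.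

## Compound list

1 | 3,5-dimethoxyphenol | COc1cc(O)cc(OC)c1 | starting material
2 | (3,5-dimethoxyphenoxy)triisopropylsilane | COc1cc(O[Si](C(C)C)(C(C)C)C(C)C)cc(OC)c1 | intermediate
3 | 2-bromopyridine | Brc1ccccn1 | starting material
4 | [2,6-dimethoxy-4-(triisopropylsilyloxy)phenyl]lithium | [Li]c1c(OC)cc(O[Si](C(C)C)(C(C)C)C(C)C)cc1OC | intermediate (not isolated)
5 | [2,6-dimethoxy-4-(triisopropylsilyloxy)phenyl]zinc chloride | Cl[Zn]c1c(OC)cc(O[Si](C(C)C)(C(C)C)C(C)C)cc1OC | intermediate (not isolated)
6 | 2-[2,6-dimethoxy-4-(triisopropylsilyloxy)phenyl]pyridine | COc1cc(O[Si](C(C)C)(C(C)C)C(C)C)cc(OC)c1-c1ccccn1 | intermediate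
7 | 2-[2,6-dimethoxy-4-(triisopropylsilyloxy)phenyl]-1-methylpyridin-1-ium iodide | C[n+]1ccccc1-c1c(OC)cc(O[Si](C(C)C)(C(C)C)C(C)C)cc1OC.[I-] | intermediate
8 | 6-[2,6-dimethoxy-4-(triisopropylsilyloxy)phenyl]-1-methyl-2,3,4,5-tetrahydropyridin-1-ium iodide | C[N+]1=C(CCCC1)c1c(OC)cc(O[Si](C(C)C)(C(C)C)C(C)C)cc1OC.[I-] | intermediate (not isolated)
9 | (R)-2-[2,6-dimethoxy-4-(triisopropylsilyloxy)phenyl]-1-methylpiperidine | CN1CCCC[C@@H]1c1c(OC)cc(O[Si](C(C)C)(C(C)C)C(C)C)cc1OC | intermediate
10 | (R)-3,5-dimethoxy-4-(1-methylpiperidin-2-yl)phenol | CN1CCCC[C@@H]1c1c(OC)cc(O)cc1OC | intermediate
11 | ethyl 3-phenylprop-2-ynoate (ethyl phenylpropiolate) | CCOC(=O)C#Cc1ccccc1 | starting material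
12 | ethyl (Z)-3-{3,5-dimethoxy-4-[(R)-1-methylpiperidin-2-yl]phenoxy}-3-phenylprop-2-enoate | CN1CCCC[C@@H]1c1c(OC)cc(O/C(=C\C(=O)OCC)c2ccccc2)cc1OC | intermediate
13 | (Z)-3-{3,5-dimethoxy-4-[(R)-1-methylpiperidin-2-yl]phenoxy}-3-phenylprop-2-enoic acid | CN1CCCC[C@@H]1c1c(OC)cc(O/C(=C\C(=O)O)c2ccccc2)cc1OC | intermediate
14 | (R)-5,7-dimethoxy-6-(1-methylpiperidin-2-yl)-2-phenyl-4H-chromen-4-one | CN1CCCC[C@@H]1c1c(OC)cc2oc(-c3ccccc3)cc(=O)c2c1OC | intermediate
15 | (R)-5,7-dihydroxy-6-(1-methylpiperidin-2-yl)-2-phenyl-4H-chromen-4-one | CN1CCCC[C@@H]1c1c(O)cc2oc(-c3ccccc3)cc(=O)c2c1O | target

## Step count and risks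

Total step count: 9. Longest linear sequence: 9 steps (1 → 15); compounds 3 and 11 are purchased and enter in steps 2 and 6.

**Step 4 (key step).**
- In iminium 8 the perpendicular aryl ring places one methoxy group over each face of the C=N+ bond. Hydride delivery may therefore be slow and the reduction may stall at the enamine stage.
- The N-methyl group gives the ligand less to hold than the N-benzyl group for which these catalysts were developed, so enantioface discrimination may be poor.
- The iodide counter-ion may also retard the catalyst.
- Fallback: setting out from 7, the ring is reduced without asymmetric induction (H2, PtO2, MeOH; then aq K2CO3) to racemic 2-[2,6-dimethoxy-4-(triisopropylsilyloxy)phenyl]-1-methylpiperidine F1. This is resolved by crystallisation with O,O'-di-p-toluoyltartaric acid of the enantiomeric series that makes the (R)-amine salt the less soluble. The di-p-toluoyltartrate salt of the (R)-amine F2 crystallises, the corresponding salt of the (S)-amine F3 stays in the mother liquor, and aqueous K2CO3 on F2 rejoins the route at 9.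

**Step 2.**
- Metalation beside the silyloxy group or anionic silyl migration would erode the regiocontrol.
- More probably, transmetalation and reductive elimination at the doubly ortho-substituted arylzinc 5 are slow, so protodemetalation back to 2 and homocoupling take over.
- Fallback: setting out from 2, aryllithium 4 is generated as before and quenched with iodine to give (4-iodo-3,5-dimethoxyphenoxy)triisopropylsilane F4, which can be purified and its substitution pattern confirmed. The hindered carbon is then the electrophile in a Negishi coupling with commercial 2-pyridylzinc bromide under Pd(PPh3)4 in THF, which rejoins the route at 6.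

**Step 8.**
- In the warm, strongly acidic medium the C2'–N1' bond, activated by two ortho methoxy groups and a para aryloxy oxygen, may ionise, with loss of configuration or elimination.
- Sulfonation of ring A, or closure of the E isomer onto the phenyl group, may compete.
- Fallback: setting out from 10, iodination ortho to the hydroxyl (NIS, MeCN/CF3CO2H, 0 °C, amine protonated) gives (R)-2-iodo-3,5-dimethoxy-4-(1-methylpiperidin-2-yl)phenol F5. Carbonylative Sonogashira coupling with phenylacetylene (CO 1 atm, PdCl2(PPh3)2, Et2NH, 60 °C) passes through (R)-1-[6-hydroxy-2,4-dimethoxy-3-(1-methylpiperidin-2-yl)phenyl]-3-phenylprop-2-yn-1-one F6, which closes by 6-endo oxa-Michael addition in the amine medium. This rejoins the route at 14 without any strong acid.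

**Step 9.**
- Cleavage may stop at the C7 ether, which is not chelated and is deactivated once the C5 oxygen and the carbonyl are bound to boron.
- If the reaction is then forced, configuration may erode by reversible C2'–N1' heterolysis through a quinone methide once the oxygens are free.
- Fallback: setting out from 14, BCl3 (CH2Cl2, −78 → 0 °C; then aq NaHCO3) removes only the chelated C5 methyl group to give (R)-5-hydroxy-7-methoxy-6-(1-methylpiperidin-2-yl)-2-phenyl-4H-chromen-4-one F7. The C7 methyl group, which belongs to a vinylogous ester, is then removed by SN2 attack of sodium ethanethiolate (NaSEt) in DMF at 100 °C, followed by aq NH4Cl. Under these basic conditions the amine is a free base and cannot act as a leaving group. This arrives at 15.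

## Further compounds

F1 | step 4 | racemic 2-[2,6-dimethoxy-4-(triisopropylsilyloxy)phenyl]-1-methylpiperidine | CN1CCCCC1c1c(OC)cc(O[Si](C(C)C)(C(C)C)C(C)C)cc1OC
F2 | step 4 | di-p-toluoyltartrate salt of the (R)-amine 9 (one enantiomer of the acid, its stereocentres left unspecified in the SMILES of F2 and F3) | CN1CCCC[C@@H]1c1c(OC)cc(O[Si](C(C)C)(C(C)C)C(C)C)cc1OC.OC(=O)C(OC(=O)c1ccc(C)cc1)C(OC(=O)c1ccc(C)cc1)C(=O)O
F3 | step 4 | di-p-toluoyltartrate salt of the (S)-amine | CN1CCCC[C@H]1c1c(OC)cc(O[Si](C(C)C)(C(C)C)C(C)C)cc1OC.OC(=O)C(OC(=O)c1ccc(C)cc1)C(OC(=O)c1ccc(C)cc1)C(=O)O
F4 | step 2 | (4-iodo-3,5-dimethoxyphenoxy)triisopropylsilane | COc1cc(O[Si](C(C)C)(C(C)C)C(C)C)cc(OC)c1I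
F5 | step 8 | (R)-2-iodo-3,5-dimethoxy-4-(1-methylpiperidin-2-yl)phenol | CN1CCCC[C@@H]1c1c(OC)cc(O)c(I)c1OC
F6 | step 8 | (R)-1-[6-hydroxy-2,4-dimethoxy-3-(1-methylpiperidin-2-yl)phenyl]-3-phenylprop-2-yn-1-one | CN1CCCC[C@@H]1c1c(OC)cc(O)c(C(=O)C#Cc2ccccc2)c1OC
F7 | step 9 | (R)-5-hydroxy-7-methoxy-6-(1-methylpiperidin-2-yl)-2-phenyl-4H-chromen-4-one | CN1CCCC[C@@H]1c1c(OC)cc2oc(-c3ccccc3)cc(=O)c2c1O
A1 | alternative 1 | tert-butyl (R)-2-(3-formyl-4-hydroxy-2,6-dimethoxyphenyl)piperidine-1-carboxylate | CC(C)(C)OC(=O)N1CCCC[C@@H]1c1c(OC)cc(O)c(C=O)c1OC
A2 | alternative 1 | 2-[dimethyl(oxo)-λ6-sulfanylidene]-1-phenylethan-1-one (benzoyl sulfoxonium ylide) | CS(C)(=O)=CC(=O)c1ccccc1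
A3 | alternative 1 | tert-butyl (R)-2-(5,7-dimethoxy-4-oxo-2-phenyl-4H-chromen-6-yl)piperidine-1-carboxylate | CC(C)(C)OC(=O)N1CCCC[C@@H]1c1c(OC)cc2oc(-c3ccccc3)cc(=O)c2c1OC
A4 | alternative 2 | (S,E)-N-[4-(benzyloxy)-2,6-dimethoxybenzylidene]-2-methylpropane-2-sulfinamide | CC(C)(C)[S@](=O)/N=C/c1c(OC)cc(OCc2ccccc2)cc1OC
A5 | alternative 2 | 4-chlorobutylmagnesium bromide | ClCCCC[Mg]Br
A6 | alternative 2 | (S)-N-[(R)-1-[4-(benzyloxy)-2,6-dimethoxyphenyl]-5-chloropentyl]-2-methylpropane-2-sulfinamide | CC(C)(C)[S@](=O)N[C@H](CCCCCl)c1c(OC)cc(OCc2ccccc2)cc1OC
A7 | alternative 3 | 1-[4-(benzyloxy)-2,6-dimethoxyphenyl]-5-chloropentan-1-one | O=C(CCCCCl)c1c(OC)cc(OCc2ccccc2)cc1OC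
A8 | alternative 3 | (R)-1-[4-(benzyloxy)-2,6-dimethoxyphenyl]-5-chloropentan-1-amine | N[C@H](CCCCCl)c1c(OC)cc(OCc2ccccc2)cc1OC
A9 | alternative 3 | (R)-2-[4-(benzyloxy)-2,6-dimethoxyphenyl]piperidine | N1CCCC[C@@H]1c1c(OC)cc(OCc2ccccc2)cc1OC
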